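**Plan**

1. Numbering: ring A = C1 (O-aryl), C2 (OH), C3 (H), C4 (Br), C5 (H), C6 (Br). Ring B = C1' (O-aryl), C2' (OH), C3' (H), C4', C5', C6' (Br).
2. Enabling feature: the bridging oxygen is boxed in by C2-OH, C6-Br, C2'-OH and C6'-Br, so O–C1 is made while C1 is still a primary sp3 carbon. C5-H is para to C2-O and sits between C4 and C6, which is where a C3 nitrodialdehyde places its nitro group.
3. Cuts, in retrosynthetic order: the two O–CH3 bonds of a dimethyl ether, a C5–N bond (added back), C4–Br and C6–Br, then C3–C4 and C1–C6 (ring A opened to ketone plus dialdehyde), then O–CH2, then the three C–Br bonds of ring B.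
4. Forward: ring B comes ready-made from guaiacol and is tribrominated, and its oxygen is alkylated with chloroacetone. Ring A is then grown on that side chain, and NO2 → NH2 → 2 Br → H completes ring A before both phenols are freed.
5. Stereochemistry: none to set. The target has no stereocentre, and rotation about the ether bonds is taken as free on the laboratory time scale.

Key step: step 3

Assumption: sodium nitromalonaldehyde is bought as its monohydrate and drawn anhydrous (the solid is impact- and heat-sensitive and is used in small lots); the diazonium salt is drawn as its hydrogen sulfate, and the boron intermediate of the last step in its simplest form, with one BBr2 group on each oxygen.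

**Step 1**
Reactants: 1 guaiacol
Product: 2 2,3,4-tribromo-6-methoxyphenol (4,5,6-tribromoguaiacol)
Conditions: Br2 (3.1 equiv), AcOH, 10 °C → rt
Reagents that add atoms: bromine, BrBr
Why: Electrophilic aromatic bromination in which the free OH sends bromine to its para and ortho carbons (C4', C6') and OMe sends the third to its para carbon (C5'), while C3', meta to OH and activated only by the ortho OMe, should stay C–H when bromine is held at three equivalents.

**Step 2**
Reactants: 2 2,3,4-tribromo-6-methoxyphenol; 3 chloroacetone
Product: 4 1-(2,3,4-tribromo-6-methoxyphenoxy)propan-2-one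
Conditions: 3 (1.3 equiv), K2CO3, DMF, 50 °C
Reagents that add atoms: none
Why: Williamson ether synthesis, in which carbonate fully deprotonates the acidic tribromophenol and its oxygen displaces chloride (SN2) at an unhindered primary carbon activated by the neighbouring carbonyl, so the ortho Br and OMe groups that would hamper an aryl–oxygen coupling matter little.

**Step 3**
Reactants: 4 1-(2,3,4-tribromo-6-methoxyphenoxy)propan-2-one; 5 sodium nitromalonaldehyde
Product: 7 2-(2,3,4-tribromo-6-methoxyphenoxy)-4-nitrophenol, via sodium nitrophenolate 6 (not isolated)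
Conditions: 5 (1.5 equiv), NaOH (1.1 equiv), EtOH–H2O, 0 °C → rt, 2–4 d; then 2 M HCl
Reagents that add atoms: none
Why: Hydroxide reversibly enolises 4 on both sides of the carbonyl, each enolate adds to one formyl carbon of 5 and water is lost, so the methyl carbon becomes C3 (new C3–C4 bond), the OCH2 carbon becomes C1 (new C1–C6 bond), the carbonyl carbon becomes C2 and the nitro-bearing carbon becomes C5. The closest known reaction type is the double-aldol (3+3) benzannulation of sodium nitromalonaldehyde with acetone, alkyl methyl ketones and dibenzyl ketones to 4-nitrophenols, applied here to a ketone whose OCH2 protons are further acidified by oxygen. Ring A closes in the second aldol as a 6-(enolendo)-exo-trig process, which is geometrically within reach because the open-chain intermediate is a delocalised push-pull anion (or still a beta-hydroxy adduct) with no fixed C3–C4 geometry. Loss of the second water leaves the aromatic, resonance-stabilised 4-nitrophenolate 6 directly, and this sink drains all the preceding equilibria. No stereocentre is formed and regiochemistry is fixed by connectivity, since the two formyl groups of 5 are equivalent and 4 carries one CH3 and one OCH2 beside its carbonyl; the selectivity needed is cross- over self-condensation, secured because 5 cannot self-condense, offers less hindered acceptor carbons than the ketone of 4, and is used in excess at low temperature. Ring B is one atom away from the reacting carbon and can turn aside, ethanol keeps the lipophilic ketone in solution, and the C–Br bonds and both ethers tolerate cold dilute hydroxide.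

**Step 4**
Reactants: 7 2-(2,3,4-tribromo-6-methoxyphenoxy)-4-nitrophenol
Product: 8 1,2,3-tribromo-5-methoxy-4-(2-methoxy-5-nitrophenoxy)benzene
Conditions: MeI, K2CO3, DMF, rt
Reagents that add atoms: iodomethane, CI
Why: Williamson O-methylation of the acidic nitrophenol, which caps C2–O with the same group as C2'–O, blocks quinone imine formation at the amine stage and lets one reagent free both phenols at the end.

**Step 5**
Reactants: 8 1,2,3-tribromo-5-methoxy-4-(2-methoxy-5-nitrophenoxy)benzene
Product: 9 4-methoxy-3-(2,3,4-tribromo-6-methoxyphenoxy)aniline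
Conditions: Fe powder, AcOH, EtOH–H2O, 75 °C
Reagents that add atoms: none
Why: Béchamp-type reduction by electron transfer from zerovalent iron, which takes nitroarenes to anilines without the hydrogenolysis of aryl bromides that catalytic hydrogenation would risk.

**Step 6**
Reactants: 9 4-methoxy-3-(2,3,4-tribromo-6-methoxyphenoxy)aniline
Product: 10 2,6-dibromo-4-methoxy-3-(2,3,4-tribromo-6-methoxyphenoxy)aniline
Conditions: NBS (2.05 equiv), MeCN, 0 °C → rt, dark
Reagents that add atoms: N-bromosuccinimide, O=C1CCC(=O)N1Br
Why: Electrophilic aromatic bromination of an aniline, in which NH2 at C5 is by far the strongest donor in the molecule, its para carbon C2 is occupied, and its ortho carbons C4 and C6 are also para and ortho to the ether oxygen, so two equivalents should stop at the 4,6-dibromide and leave C3 (meta to N) and C3' (on the tribrominated ring) untouched.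

**Step 7**
Reactants: 10 2,6-dibromo-4-methoxy-3-(2,3,4-tribromo-6-methoxyphenoxy)aniline
Product: 12 1,2,3-tribromo-4-(2,4-dibromo-6-methoxyphenoxy)-5-methoxybenzene, via arenediazonium hydrogen sulfate 11 (not isolated)
Conditions: NaNO2, conc. H2SO4–AcOH, 0–5 °C; then 50% aq. H3PO2, Cu2O (cat.), 0 °C → rt
Reagents that add atoms: sodium nitrite, [Na+].[O-]N=O (one N, held in 11 only); sulfuric acid, OS(=O)(=O)O (counter-ion of 11 only)
Why: Diazotisation followed by hydrodediazoniation with hypophosphorous acid (radical chain, the aryl radical taking H from H3PO2) is the classical way to erase an amino director from 2,6-dibromoanilines; nitrosylsulfuric acid copes with the weakly basic amine, and the absence of chloride avoids halogen exchange at the ortho C–Br bonds activated by the diazonium group.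

**Step 8**
Reactants: 12 1,2,3-tribromo-4-(2,4-dibromo-6-methoxyphenoxy)-5-methoxybenzene
Product: 14 3,4,5-tribromo-2-(2,4-dibromo-6-hydroxyphenoxy)phenol, via bis(dibromoboryl) ether 13 (not isolated)
Conditions: BBr3 (5 equiv), CH2Cl2, −78 °C → rt; then ice–H2O
Reagents that add atoms: boron tribromide, BrB(Br)Br (B and Br held in 13 only)
Why: Lewis-acid cleavage of aryl methyl ethers, in which BBr3 binds each methoxy oxygen, bromide attacks the methyl carbon (SN2) and hydrolysis of the aryl borates frees both phenols, while the diaryl ether (no sp3 carbon on oxygen) and the five C–Br bonds are inert.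

**Compound list**

1 | guaiacol (2-methoxyphenol) | COc1ccccc1O | starting material
2 | 2,3,4-tribromo-6-methoxyphenol (4,5,6-tribromoguaiacol) | COc1cc(Br)c(Br)c(Br)c1O | intermediate
3 | chloroacetone | CC(=O)CCl | starting material
4 | 1-(2,3,4-tribromo-6-methoxyphenoxy)propan-2-one | CC(=O)COc1c(OC)cc(Br)c(Br)c1Br | intermediate
5 | sodium nitromalonaldehyde (sodium 2-nitro-3-oxoprop-1-en-1-olate, sold as the monohydrate) | O=CC(=C[O-])[N+](=O)[O-].[Na+] | starting material
6 | sodium 2-(2,3,4-tribromo-6-methoxyphenoxy)-4-nitrophenolate | [Na+].[O-]c1ccc([N+](=O)[O-])cc1Oc1c(OC)cc(Br)c(Br)c1Br | intermediate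
7 | 2-(2,3,4-tribromo-6-methoxyphenoxy)-4-nitrophenol | Oc1ccc([N+](=O)[O-])cc1Oc1c(OC)cc(Br)c(Br)c1Br | intermediate
8 | 1,2,3-tribromo-5-methoxy-4-(2-methoxy-5-nitrophenoxy)benzene | COc1ccc([N+](=O)[O-])cc1Oc1c(OC)cc(Br)c(Br)c1Br | intermediate
9 | 4-methoxy-3-(2,3,4-tribromo-6-methoxyphenoxy)aniline | COc1ccc(N)cc1Oc1c(OC)cc(Br)c(Br)c1Br | intermediate
10 | 2,6-dibromo-4-methoxy-3-(2,3,4-tribromo-6-methoxyphenoxy)aniline | COc1cc(Br)c(N)c(Br)c1Oc1c(OC)cc(Br)c(Br)c1Br | intermediate
11 | 2,6-dibromo-4-methoxy-3-(2,3,4-tribromo-6-methoxyphenoxy)benzenediazonium hydrogen sulfate | COc1cc(Br)c([N+]#N)c(Br)c1Oc1c(OC)cc(Br)c(Br)c1Br.OS(=O)(=O)[O-] | intermediate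
12 | 1,2,3-tribromo-4-(2,4-dibromo-6-methoxyphenoxy)-5-methoxybenzene | COc1cc(Br)cc(Br)c1Oc1c(OC)cc(Br)c(Br)c1Br | intermediate
13 | O,O'-bis(dibromoboryl) derivative of the target diphenol | BrB(Br)Oc1cc(Br)cc(Br)c1Oc1c(OB(Br)Br)cc(Br)c(Br)c1Br | intermediate
14 | 3,4,5-tribromo-2-(2,4-dibromo-6-hydroxyphenoxy)phenol (CNP0189648.0) | Oc1cc(Br)cc(Br)c1Oc1c(O)cc(Br)c(Br)c1Br | target

**Step count**

Total step count: 8. Longest linear sequence: 8 (1 → 14).

**Steps most likely to fail**

**Step 3.**
- Risk: base-induced decay of the dialdehyde salt and self-aldol of the ketone may overtake cross-condensation. The second aldol at the crowded OCH2 carbon may also stall at the open-chain stage.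
- Fallback: this gives up ring construction and makes O–C1 by metal-free O-arylation. It sets out from 2 and rejoins at 8.
- Commercial 2-iodo-4-nitroanisole (COc1ccc(cc1I)[N+](=O)[O-]) is oxidised with mCPBA in the presence of TsOH and anisole. This gives (4-methoxyphenyl)(2-methoxy-5-nitrophenyl)iodonium 4-methylbenzenesulfonate F1.
- The potassium salt of 2 (K2CO3 or t-BuOK, MeCN or THF, rt to 50 °C) then undergoes ligand coupling at trivalent iodine.
- The electron-poor nitroaryl group should be the one transferred, which delivers 8 directly.
- No transition metal is present, so the C–Br bonds are not at risk, and hindered phenols are established partners in this reaction type.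

**Step 6.**
- Risk: the brominating agent may oxidise the electron-rich 4-alkoxyaniline (ipso attack at C2, quinone imine formation). Stoichiometric control may also slip towards under- or over-bromination.
- Fallback: this tames the director for the first bromination and releases it only for the second. It sets out from 9 and rejoins at 10.
- Acetylation (Ac2O, pyridine) gives N-[4-methoxy-3-(2,3,4-tribromo-6-methoxyphenoxy)phenyl]acetamide F2.
- One equivalent of Br2 in AcOH should brominate only C4, which is ortho to NHAc and para to the ether oxygen. The product is N-[2-bromo-4-methoxy-5-(2,3,4-tribromo-6-methoxyphenoxy)phenyl]acetamide F3.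
- Hydrolysis (HCl, EtOH, reflux) frees 2-bromo-4-methoxy-5-(2,3,4-tribromo-6-methoxyphenoxy)aniline F4.
- F4 is already deactivated by one bromine. One equivalent of NBS can attack it only at C6, the sole open site ortho or para to nitrogen, to give 10.

**Step 1.**
- Risk: the third bromination may show poor site control (C3' against C5'), or run on to tetrabromination, and the mixture may be hard to separate.
- Fallback: this installs the difficult bromine first under a different director. It sets out from 1 and rejoins at 2.
- Acetylation (Ac2O, pyridine) gives 2-methoxyphenyl acetate F5, in which OMe is the dominant donor.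
- Monobromination (NBS, MeCN) therefore goes para to OMe and gives 5-bromo-2-methoxyphenyl acetate F6.
- Saponification (NaOH, MeOH–H2O, then acid) gives 5-bromo-2-methoxyphenol F7.
- Two equivalents of Br2 in AcOH are then steered by the free OH to its para and ortho carbons only, giving 2.

**Further compounds**

F1 | step 3 | (4-methoxyphenyl)(2-methoxy-5-nitrophenyl)iodonium 4-methylbenzenesulfonate | COc1ccc([I+]c2cc([N+](=O)[O-])ccc2OC)cc1.Cc1ccc(S(=O)(=O)[O-])cc1
F2 | step 6 | N-[4-methoxy-3-(2,3,4-tribromo-6-methoxyphenoxy)phenyl]acetamide | COc1ccc(NC(C)=O)cc1Oc1c(OC)cc(Br)c(Br)c1Br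
F3 | step 6 | N-[2-bromo-4-methoxy-5-(2,3,4-tribromo-6-methoxyphenoxy)phenyl]acetamide | COc1cc(Br)c(NC(C)=O)cc1Oc1c(OC)cc(Br)c(Br)c1Br
F4 | step 6 | 2-bromo-4-methoxy-5-(2,3,4-tribromo-6-methoxyphenoxy)aniline | COc1cc(Br)c(N)cc1Oc1c(OC)cc(Br)c(Br)c1Br
F5 | step 1 | 2-methoxyphenyl acetate | COc1ccccc1OC(C)=O
F6 | step 1 | 5-bromo-2-methoxyphenyl acetate | COc1ccc(Br)cc1OC(C)=O
F7 | step 1 | 5-bromo-2-methoxyphenol | COc1ccc(Br)cc1O
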